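**Plan**

- Numbering used here: ring C1 (the CH2 between the stereocentre and the vinylic CH) → C2=C3(CO2H) → C4, C5 → C6=C7(Me) → C8, C9 → C10=C11(Me) → C12, C13 → C14 (stereocentre); side chain C15(=CH2)–C16–C17–C18=C19Me2.
- Cuts: C1–C2 (ring closure, C14–H made in the same operation); C15=CH2 traced back to a temporary C15 carbinol; C12–C13 (allyl dianion + allylic bromide); C10=C11 (Z-selective olefination); C8–C9 with C6=C7 (Johnson–Claisen); C3–C4 with C2–I (carbomagnesiation/iodination of propargyl alcohol).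
- Forward: the open chain is grown from the iodoalkene end C2 to C12 (steps 1–9) and joined to the C13–C19 alcohol (step 12). The only ring, the 14-membered carbocycle, is closed last at C1–C2 (step 13); C15 is then returned to C=CH2 and C3–CH2O raised to CO2H.
- Enabling feature: C1 is both the sp3 partner of vinylic C2 and the CH2 end of a latent 1,1-disubstituted alkene C14=C1. Its allylic neighbour C15 is sp2 in the target, so it can be carried as a silyloxy stereocentre (a C–O bond absent from the target) that steers hydroboration and is erased afterwards.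
- Stereochemistry: C14 (R) from 14,15-anti hydroboration under control of (15S)-OSi (Sharpless kinetic resolution); 2Z from anti-carbomagnesiation plus stereoretentive coupling; 6E from the chair Claisen; 10Z from the Still–Gennari reagent.

Key step: step 13

**Route**

Step 1
Reactants: 1 2-(2-bromoethyl)-1,3-dioxolane; 2 prop-2-yn-1-ol
Product: 5 (2Z)-2-[2-(1,3-dioxolan-2-yl)ethyl]-3-iodoprop-2-en-1-ol, via Grignard reagent 3 (not isolated), via oxamagnesole 4 (not isolated)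
Conditions: Mg, THF, 25 °C; 3 (2.5 equiv) added to 2, CuI (10 mol%), THF–Et2O, −10 °C → rt; then I2, −40 → 0 °C
Reagents that add atoms: iodine, [I][I]
Why: Copper-catalysed anti-carbomagnesiation of the propargylic magnesium alkoxide puts the alkyl group on the carbinol-bearing alkyne carbon and magnesium on the terminal carbon inside a five-membered O–Mg chelate, so iodinolysis with retention should give the alkenyl iodide with iodine cis to CH2OH (the future 2Z geometry).

Step 2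
Reactants: 5 (2Z)-2-[2-(1,3-dioxolan-2-yl)ethyl]-3-iodoprop-2-en-1-ol
Product: 6 2-[(3Z)-4-iodo-3-{[(4-methoxybenzyl)oxy]methyl}but-3-en-1-yl]-1,3-dioxolane
Conditions: NaH, 4-methoxybenzyl chloride, Bu4NI (cat.), THF–DMF, 0 °C → rt
Reagents that add atoms: 4-methoxybenzyl chloride, COc1ccc(CCl)cc1
Why: Williamson etherification of the primary allylic alkoxide; the alkenyl iodide has no hydrogen placed for elimination and should survive.

Step 3
Reactants: 6 2-[(3Z)-4-iodo-3-{[(4-methoxybenzyl)oxy]methyl}but-3-en-1-yl]-1,3-dioxolane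
Product: 7 (4Z)-5-iodo-4-{[(4-methoxybenzyl)oxy]methyl}pent-4-enal
Conditions: PPTS (cat.), acetone–H2O, 60 °C
Reagents that add atoms: water, O
Why: Mild acid-catalysed acetal hydrolysis should free the C6 aldehyde while the PMB ether and the alkenyl iodide stay intact.

Step 4
Reactants: 7 (4Z)-5-iodo-4-{[(4-methoxybenzyl)oxy]methyl}pent-4-enal
Product: 8 (6Z)-7-iodo-6-{[(4-methoxybenzyl)oxy]methyl}-2-methylhepta-1,6-dien-3-ol (racemic at C3)
Conditions: isopropenylmagnesium bromide, THF, −78 °C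
Reagents that add atoms: isopropenylmagnesium bromide, C=C(C)[Mg]Br
Why: Grignard 1,2-addition to the aldehyde, with the unactivated alkenyl iodide inert at −78 °C; the new carbinol centre is racemic and is destroyed in step 5.

Step 5
Reactants: 8 (6Z)-7-iodo-6-{[(4-methoxybenzyl)oxy]methyl}-2-methylhepta-1,6-dien-3-ol
Product: 10 ethyl (4E,8Z)-9-iodo-8-{[(4-methoxybenzyl)oxy]methyl}-4-methylnona-4,8-dienoate, via ketene acetal 9 (not isolated)
Conditions: MeC(OEt)3, EtCO2H (cat.), 140 °C, EtOH distilled off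
Reagents that add atoms: triethyl orthoacetate, CCOC(C)(OCC)OCC
Why: Johnson–Claisen [3,3] rearrangement through a chair transition state with the C6 substituent equatorial should form C8–C9 and the 6E trisubstituted alkene.

Step 6
Reactants: 10 ethyl (4E,8Z)-9-iodo-8-{[(4-methoxybenzyl)oxy]methyl}-4-methylnona-4,8-dienoate
Product: 11 (4E,8Z)-9-iodo-8-{[(4-methoxybenzyl)oxy]methyl}-4-methylnona-4,8-dienal
Conditions: i-Bu2AlH (1.1 equiv), CH2Cl2, −78 °C; aq. potassium sodium tartrate (KNaC4H4O6) work-up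
Reagents that add atoms: none
Why: Partial ester reduction; the tetrahedral aluminium hemiacetal is stable at −78 °C and releases the C10 aldehyde only on work-up.

Step 7
Reactants: 11 (4E,8Z)-9-iodo-8-{[(4-methoxybenzyl)oxy]methyl}-4-methylnona-4,8-dienal
Product: 12 methyl (2Z,6E,10Z)-11-iodo-10-{[(4-methoxybenzyl)oxy]methyl}-2,6-dimethylundeca-2,6,10-trienoate
Conditions: (CF3CH2O)2P(O)CH(Me)CO2Me, KN(SiMe3)2, 18-crown-6, THF, −78 °C
Reagents that add atoms: methyl 2-[bis(2,2,2-trifluoroethoxy)phosphoryl]propanoate, COC(=O)C(C)P(=O)(OCC(F)(F)F)OCC(F)(F)F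
Why: Still–Gennari olefination; the electron-poor phosphonate with a dissociated potassium counter-ion eliminates fast from the kinetic adduct, which should place the ester carbon (C12) cis to C9 (10Z).

Step 8
Reactants: 12 methyl (2Z,6E,10Z)-11-iodo-10-{[(4-methoxybenzyl)oxy]methyl}-2,6-dimethylundeca-2,6,10-trienoate
Product: 13 (2Z,6E,10Z)-11-iodo-10-{[(4-methoxybenzyl)oxy]methyl}-2,6-dimethylundeca-2,6,10-trien-1-ol
Conditions: i-Bu2AlH (2.5 equiv), CH2Cl2, −78 °C
Reagents that add atoms: none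
Why: 1,2-reduction of the enoate to the allylic alcohol leaves the alkene geometry untouched.

Step 9
Reactants: 13 (2Z,6E,10Z)-11-iodo-10-{[(4-methoxybenzyl)oxy]methyl}-2,6-dimethylundeca-2,6,10-trien-1-ol
Product: 14 (1Z,5E,9Z)-11-bromo-1-iodo-2-{[(4-methoxybenzyl)oxy]methyl}-6,10-dimethylundeca-1,5,9-triene
Conditions: CBr4, PPh3, CH2Cl2, −30 °C; used at once
Reagents that add atoms: carbon tetrabromide, BrC(Br)(Br)Br
Why: Appel bromination by SN2 displacement of the alkoxyphosphonium ion at the primary allylic carbon; low temperature should suppress allylic transposition and Z/E scrambling.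

Step 10
Reactants: 15 5-bromo-2-methylpent-2-ene; 16 2-methylprop-2-enal
Product: 18 rac-2,7-dimethylocta-1,6-dien-3-ol, via Grignard reagent 17 (not isolated)
Conditions: Mg, THF; then 16, −78 °C
Reagents that add atoms: none
Why: Grignard 1,2-addition to the enal gives the racemic 2-methylallylic alcohol that carries C1, C13–C19.

Step 11
Reactants: 18 rac-2,7-dimethylocta-1,6-dien-3-ol
Product: 19 (3S)-2,7-dimethylocta-1,6-dien-3-ol
Conditions: Ti(Oi-Pr)4 (cat.), D-(−)-diisopropyl tartrate, t-BuOOH (0.6 equiv), 4 Å sieves, CH2Cl2, −20 °C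
Reagents that add atoms: none
Why: Sharpless kinetic resolution; the catalyst formed from Ti(Oi-Pr)4 and D-(−)-diisopropyl tartrate epoxidises the (R)-alcohol faster, so the (S)-alcohol (the temporary C15 stereocentre) should be recovered in high enantiomeric purity.

Step 12
Reactants: 19 (3S)-2,7-dimethylocta-1,6-dien-3-ol; 14 (1Z,5E,9Z)-11-bromo-1-iodo-2-{[(4-methoxybenzyl)oxy]methyl}-6,10-dimethylundeca-1,5,9-triene
Product: 22 tert-butyl{[(1Z,5E,9Z,14S)-1-iodo-2-{[(4-methoxybenzyl)oxy]methyl}-6,10,18-trimethyl-13-methylidenenonadeca-1,5,9,17-tetraen-14-yl]oxy}dimethylsilane, via dianion 20 (not isolated), via lithium alkoxide 21 (not isolated)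
Conditions: n-BuLi (2.0 equiv), TMEDA, Et2O–hexane, 0 °C → rt; then 14 (0.8 equiv), THF, −78 °C; then t-BuMe2SiOTf, −78 → 0 °C
Reagents that add atoms: tert-butyldimethylsilyl trifluoromethanesulfonate, CC(C)(C)[Si](C)(C)OS(=O)(=O)C(F)(F)F
Why: Alkoxide-directed allylic lithiation of the 2-methyl group gives an allyl anion whose two CH2 termini are equivalent, so SN2 alkylation by the primary allylic bromide should form C12–C13 as one constitution without touching C15, and the silyl triflate then traps the alkoxide.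

Step 13
Reactants: 22 tert-butyl{[(1Z,5E,9Z,14S)-1-iodo-2-{[(4-methoxybenzyl)oxy]methyl}-6,10,18-trimethyl-13-methylidenenonadeca-1,5,9,17-tetraen-14-yl]oxy}dimethylsilane
Product: 24 tert-butyl{[(1S)-1-[(1R,3Z,7E,11Z)-4-{[(4-methoxybenzyl)oxy]methyl}-8,12-dimethylcyclotetradeca-3,7,11-trien-1-yl]-5-methylhex-4-en-1-yl]oxy}dimethylsilane, via alkylborane 23 (not isolated)
Conditions: 9-BBN dimer, THF, 0 °C → rt; H2O; then slow addition to Pd(dppf)Cl2 (15 mol%), AsPh3, Cs2CO3, DMF–THF–H2O, 50 °C (about 2 mM)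
Reagents that add atoms: none
Why: 9-BBN adds to the C14=C1 bond with boron on C1 and hydrogen on C14, and the hydroxide-activated B-alkyl-9-BBN transmetalates to the alkenylpalladium iodide formed by oxidative addition of zerovalent palladium into C2–I, after which reductive elimination forms C1–C2. The closest known reaction type is the substrate-controlled 9-BBN hydroboration of a 2-substituted allylic silyl ether run in tandem with a B-alkyl Suzuki–Miyaura macrocyclisation onto an alkenyl iodide. The only ring of the target, the 14-membered carbocycle, is closed by this intramolecular C(sp3)–C(sp2) coupling, with the new bond and the C2=C3 alkene both endocyclic. C14 is created in the hydroboration: in the conformer that minimises allylic strain (C15–H eclipsing the alkene) the bulky borane attacks the face anti to the C16 chain, giving the 14,15-anti adduct, so (15S)-OSi should dictate (14R). The step needs hydroboration of the single 1,1-disubstituted alkene beside three trisubstituted alkenes and the iodoalkene (secured by the strong preference of 9-BBN for the less substituted alkene), retention of the 2Z geometry (oxidative addition and reductive elimination both retain configuration) and cyclisation over oligomerisation (slow addition at high dilution).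

Step 14
Reactants: 24 tert-butyl{[(1S)-1-[(1R,3Z,7E,11Z)-4-{[(4-methoxybenzyl)oxy]methyl}-8,12-dimethylcyclotetradeca-3,7,11-trien-1-yl]-5-methylhex-4-en-1-yl]oxy}dimethylsilane
Product: 25 (1S)-1-[(1R,3Z,7E,11Z)-4-{[(4-methoxybenzyl)oxy]methyl}-8,12-dimethylcyclotetradeca-3,7,11-trien-1-yl]-5-methylhex-4-en-1-ol
Conditions: Bu4NF, THF, 40 °C
Reagents that add atoms: none
Why: Fluoride-driven desilylation frees the C15 alcohol; the PMB ether is stable, and the minor 14,15-syn diastereomer is removed here by chromatography.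

Step 15
Reactants: 25 (1S)-1-[(1R,3Z,7E,11Z)-4-{[(4-methoxybenzyl)oxy]methyl}-8,12-dimethylcyclotetradeca-3,7,11-trien-1-yl]-5-methylhex-4-en-1-ol
Product: 26 1-[(1R,3Z,7E,11Z)-4-{[(4-methoxybenzyl)oxy]methyl}-8,12-dimethylcyclotetradeca-3,7,11-trien-1-yl]-5-methylhex-4-en-1-one
Conditions: Dess–Martin periodinane, NaHCO3, CH2Cl2, 0 °C
Reagents that add atoms: none
Why: Buffered Dess–Martin oxidation is neutral and fast, so the ketone should form without enolisation toward C14.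

Step 16
Reactants: 26 1-[(1R,3Z,7E,11Z)-4-{[(4-methoxybenzyl)oxy]methyl}-8,12-dimethylcyclotetradeca-3,7,11-trien-1-yl]-5-methylhex-4-en-1-one
Product: 27 (1R,3Z,7E,11Z)-4-{[(4-methoxybenzyl)oxy]methyl}-8,12-dimethyl-1-(6-methylhepta-1,5-dien-2-yl)cyclotetradeca-3,7,11-triene
Conditions: Cp2Ti(μ-Cl)(μ-CH2)AlMe2, pyridine (cat.), THF–toluene, −40 → 0 °C
Reagents that add atoms: Tebbe reagent Cp2Ti(μ-Cl)(μ-CH2)AlMe2, C[Al-]1(C)C[Ti]([Cl+]1)(C2C=CC=C2)C3C=CC=C3
Why: Tebbe methylenation ([2+2] addition of Cp2Ti=CH2 to the carbonyl and cycloreversion of the oxatitanacyclobutane) is non-basic, so C15=CH2 should be installed without epimerising C14.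

Step 17
Reactants: 27 (1R,3Z,7E,11Z)-4-{[(4-methoxybenzyl)oxy]methyl}-8,12-dimethyl-1-(6-methylhepta-1,5-dien-2-yl)cyclotetradeca-3,7,11-triene
Product: 28 [(1Z,4E,8Z,12R)-5,9-dimethyl-12-(6-methylhepta-1,5-dien-2-yl)cyclotetradeca-1(14),4,8-trien-1-yl]methanol
Conditions: DDQ, CH2Cl2–pH 7 buffer, 0 °C
Reagents that add atoms: none
Why: Oxidative PMB cleavage (hydride abstraction at the electron-rich benzylic position, then hydrolysis) is selective for the ether over the isolated alkenes.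

Step 18
Reactants: 28 [(1Z,4E,8Z,12R)-5,9-dimethyl-12-(6-methylhepta-1,5-dien-2-yl)cyclotetradeca-1(14),4,8-trien-1-yl]methanol
Product: 30 (1Z,4E,8Z,12R)-5,9-dimethyl-12-(6-methylhepta-1,5-dien-2-yl)cyclotetradeca-1(14),4,8-triene-1-carboxylic acid, via enal 29 (not isolated)
Conditions: MnO2, CH2Cl2, rt, filter; then NaClO2, NaH2PO4, 2-methylbut-2-ene, t-BuOH–H2O, 0 °C → rt
Reagents that add atoms: sodium chlorite NaClO2, [Na+].[O-]Cl=O
Why: Allylic oxidation with MnO2 followed by Pinnick oxidation should give the acid without isomerising the 2Z alkene; the scavenger protects the other alkenes from HOCl.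

**Compound list**

1 | 2-(2-bromoethyl)-1,3-dioxolane | BrCCC1OCCO1 | starting material
2 | prop-2-yn-1-ol | C#CCO | starting material
3 | [2-(1,3-dioxolan-2-yl)ethyl]magnesium bromide | Br[Mg]CCC1OCCO1 | intermediate
4 | 4-[2-(1,3-dioxolan-2-yl)ethyl]-2,5-dihydro-1,2-oxamagnesole (cyclic alkenylmagnesium alkoxide) | [Mg]1OCC(CCC2OCCO2)=C1 | intermediate
5 | (2Z)-2-[2-(1,3-dioxolan-2-yl)ethyl]-3-iodoprop-2-en-1-ol | OC/C(=C\I)CCC1OCCO1 | intermediate
6 | 2-[(3Z)-4-iodo-3-{[(4-methoxybenzyl)oxy]methyl}but-3-en-1-yl]-1,3-dioxolane | COc1ccc(COC/C(=C\I)CCC2OCCO2)cc1 | intermediate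
7 | (4Z)-5-iodo-4-{[(4-methoxybenzyl)oxy]methyl}pent-4-enal | COc1ccc(COC/C(=C\I)CCC=O)cc1 | intermediate
8 | (6Z)-7-iodo-6-{[(4-methoxybenzyl)oxy]methyl}-2-methylhepta-1,6-dien-3-ol (racemic) | COc1ccc(COC/C(=C\I)CCC(O)C(C)=C)cc1 | intermediate
9 | 1-ethoxyethenyl ether of 8 (mixed ketene acetal) | C=C(OCC)OC(CC/C(COCc1ccc(OC)cc1)=C/I)C(C)=C | intermediate
10 | ethyl (4E,8Z)-9-iodo-8-{[(4-methoxybenzyl)oxy]methyl}-4-methylnona-4,8-dienoate | CCOC(=O)CC/C(C)=C/CC/C(COCc1ccc(OC)cc1)=C/I | intermediate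
11 | (4E,8Z)-9-iodo-8-{[(4-methoxybenzyl)oxy]methyl}-4-methylnona-4,8-dienal | O=CCC/C(C)=C/CC/C(COCc1ccc(OC)cc1)=C/I | intermediate
12 | methyl (2Z,6E,10Z)-11-iodo-10-{[(4-methoxybenzyl)oxy]methyl}-2,6-dimethylundeca-2,6,10-trienoate | COC(=O)/C(C)=C\CC/C(C)=C/CC/C(COCc1ccc(OC)cc1)=C/I | intermediate
13 | (2Z,6E,10Z)-11-iodo-10-{[(4-methoxybenzyl)oxy]methyl}-2,6-dimethylundeca-2,6,10-trien-1-ol | OC/C(C)=C\CC/C(C)=C/CC/C(COCc1ccc(OC)cc1)=C/I | intermediate
14 | (1Z,5E,9Z)-11-bromo-1-iodo-2-{[(4-methoxybenzyl)oxy]methyl}-6,10-dimethylundeca-1,5,9-triene | BrC/C(C)=C\CC/C(C)=C/CC/C(COCc1ccc(OC)cc1)=C/I | intermediate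
15 | 5-bromo-2-methylpent-2-ene | CC(C)=CCCBr | starting material
16 | 2-methylprop-2-enal | C=C(C)C=O | starting material
17 | (4-methylpent-3-en-1-yl)magnesium bromide | CC(C)=CCC[Mg]Br | intermediate
18 | rac-2,7-dimethylocta-1,6-dien-3-ol | CC(C)=CCCC(O)C(C)=C | intermediate
19 | (3S)-2,7-dimethylocta-1,6-dien-3-ol | CC(C)=CCC[C@H](O)C(C)=C | intermediate
20 | lithium (3S)-2-(lithiomethyl)-7-methylocta-1,6-dien-3-olate (dianion of 19) | CC(C)=CCC[C@H](O[Li])C(=C)C[Li] | intermediate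
21 | lithium (1Z,5E,9Z,14S)-1-iodo-2-{[(4-methoxybenzyl)oxy]methyl}-6,10,18-trimethyl-13-methylidenenonadeca-1,5,9,17-tetraen-14-olate | CC(C)=CCC[C@H](O[Li])C(=C)CC/C(C)=C\CC/C(C)=C/CC/C(COCc1ccc(OC)cc1)=C/I | intermediate
22 | tert-butyl{[(1Z,5E,9Z,14S)-1-iodo-2-{[(4-methoxybenzyl)oxy]methyl}-6,10,18-trimethyl-13-methylidenenonadeca-1,5,9,17-tetraen-14-yl]oxy}dimethylsilane | CC(C)=CCC[C@H](O[Si](C)(C)C(C)(C)C)C(=C)CC/C(C)=C\CC/C(C)=C/CC/C(COCc1ccc(OC)cc1)=C/I | intermediate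
23 | 9-[(2S,3S)-3-[(tert-butyldimethylsilyl)oxy]-2-[(3Z,7E,11Z)-12-iodo-11-{[(4-methoxybenzyl)oxy]methyl}-3,7-dimethyldodeca-3,7,11-trien-1-yl]-7-methyloct-6-en-1-yl]-9-borabicyclo[3.3.1]nonane | CC(C)=CCC[C@H](O[Si](C)(C)C(C)(C)C)[C@@H](CB1C2CCCC1CCC2)CC/C(C)=C\CC/C(C)=C/CC/C(COCc1ccc(OC)cc1)=C/I | intermediate
24 | tert-butyl{[(1S)-1-[(1R,3Z,7E,11Z)-4-{[(4-methoxybenzyl)oxy]methyl}-8,12-dimethylcyclotetradeca-3,7,11-trien-1-yl]-5-methylhex-4-en-1-yl]oxy}dimethylsilane | CC(C)=CCC[C@H](O[Si](C)(C)C(C)(C)C)[C@H]1C/C=C(\COCc2ccc(OC)cc2)CC/C=C(\C)CC/C=C(/C)CC1 | intermediate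
25 | (1S)-1-[(1R,3Z,7E,11Z)-4-{[(4-methoxybenzyl)oxy]methyl}-8,12-dimethylcyclotetradeca-3,7,11-trien-1-yl]-5-methylhex-4-en-1-ol | CC(C)=CCC[C@H](O)[C@H]1C/C=C(\COCc2ccc(OC)cc2)CC/C=C(\C)CC/C=C(/C)CC1 | intermediate
26 | 1-[(1R,3Z,7E,11Z)-4-{[(4-methoxybenzyl)oxy]methyl}-8,12-dimethylcyclotetradeca-3,7,11-trien-1-yl]-5-methylhex-4-en-1-one | CC(C)=CCCC(=O)[C@H]1C/C=C(\COCc2ccc(OC)cc2)CC/C=C(\C)CC/C=C(/C)CC1 | intermediate
27 | (1R,3Z,7E,11Z)-4-{[(4-methoxybenzyl)oxy]methyl}-8,12-dimethyl-1-(6-methylhepta-1,5-dien-2-yl)cyclotetradeca-3,7,11-triene | C=C(CCC=C(C)C)[C@H]1C/C=C(\COCc2ccc(OC)cc2)CC/C=C(\C)CC/C=C(/C)CC1 | intermediate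
28 | [(1Z,4E,8Z,12R)-5,9-dimethyl-12-(6-methylhepta-1,5-dien-2-yl)cyclotetradeca-1(14),4,8-trien-1-yl]methanol | C=C(CCC=C(C)C)[C@H]1C/C=C(\CO)CC/C=C(\C)CC/C=C(/C)CC1 | intermediate
29 | (1Z,4E,8Z,12R)-5,9-dimethyl-12-(6-methylhepta-1,5-dien-2-yl)cyclotetradeca-1(14),4,8-triene-1-carbaldehyde | C=C(CCC=C(C)C)[C@H]1C/C=C(\C=O)CC/C=C(\C)CC/C=C(/C)CC1 | intermediate
30 | (1Z,4E,8Z,12R)-5,9-dimethyl-12-(6-methylhepta-1,5-dien-2-yl)cyclotetradeca-1(14),4,8-triene-1-carboxylic acid | C=C(CCC=C(C)C)[C@H]1C/C=C(\C(=O)O)CC/C=C(\C)CC/C=C(/C)CC1 | target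

**Count**

Total steps: 18. Longest linear sequence: 16 steps (steps 1–9, then 12–18); steps 10–11 form the second branch.

**Steps most likely to fail**

1. Step 13. What may go wrong: incomplete facial control in the hydroboration (the syn pathway leads, once C15 is erased, to the enantiomer of the target), slow transmetalation of the β-branched alkylborane, and oligomerisation or protodeboronation during ring closure. Fallback, from 22 back to 24: hydroboration with 9-BBN followed by oxidative work-up (NaBO3·4H2O) should give the primary alcohol (2R,3S)-3-[(tert-butyldimethylsilyl)oxy]-2-[(3Z,7E,11Z)-12-iodo-11-{[(4-methoxybenzyl)oxy]methyl}-3,7-dimethyldodeca-3,7,11-trien-1-yl]-7-methyloct-6-en-1-ol F1, from which the syn isomer is removed by chromatography. Treatment with I2, PPh3 and imidazole should then give the primary iodide tert-butyl{[(1Z,5E,9Z,13S,14S)-1-iodo-13-(iodomethyl)-2-{[(4-methoxybenzyl)oxy]methyl}-6,10,18-trimethylnonadeca-1,5,9,17-tetraen-14-yl]oxy}dimethylsilane F2. Zn dust (activated with 1,2-dibromoethane and Me3SiCl, THF, 40 °C) should insert only into the alkyl C–I bond to give iodo{(2S,3S)-3-[(tert-butyldimethylsilyl)oxy]-2-[(3Z,7E,11Z)-12-iodo-11-{[(4-methoxybenzyl)oxy]methyl}-3,7-dimethyldodeca-3,7,11-trien-1-yl]-7-methyloct-6-en-1-yl}zinc F3, which is added slowly to Pd(PPh3)4 in THF–NMP at 50 °C; the intramolecular Negishi coupling onto the alkenyl iodide gives 24.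

2. Step 12. What may go wrong: incomplete or misdirected allylic lithiation, SN2' attack on the allylic bromide, or halogen–metal exchange at the alkenyl iodide. Fallback, from 14 back to 22: Li2CuCl4-catalysed coupling of 14 with Grignard reagent 3 (THF, −78 °C) should give 2-[(4Z,8E,12Z)-13-iodo-12-{[(4-methoxybenzyl)oxy]methyl}-4,8-dimethyltrideca-4,8,12-trien-1-yl]-1,3-dioxolane F4. Hydrolysis (PPTS, acetone–water) gives (5Z,9E,13Z)-14-iodo-13-{[(4-methoxybenzyl)oxy]methyl}-5,9-dimethyltetradeca-5,9,13-trienal F5. α-Methylenation with dimethyl(methylidene)ammonium iodide and Et3N gives (5Z,9E,13Z)-14-iodo-13-{[(4-methoxybenzyl)oxy]methyl}-5,9-dimethyl-2-methylidenetetradeca-5,9,13-trienal F6. Addition of Grignard reagent 17 at −78 °C gives rac-(1Z,5E,9Z)-1-iodo-2-{[(4-methoxybenzyl)oxy]methyl}-6,10,18-trimethyl-13-methylidenenonadeca-1,5,9,17-tetraen-14-ol F7. Sharpless kinetic resolution with D-(−)-diisopropyl tartrate should leave the (14S)-alcohol (1Z,5E,9Z,14S)-1-iodo-2-{[(4-methoxybenzyl)oxy]methyl}-6,10,18-trimethyl-13-methylidenenonadeca-1,5,9,17-tetraen-14-ol F8, and t-BuMe2SiOTf with 2,6-lutidine gives 22.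

3. Step 16 (with the ketone made in step 15). What may go wrong: enolisation of the α-branched ketone toward C14 during methylenation, which would racemise the only remaining stereocentre. Fallback, from 26 back to 27: addition of Me3SiCH2Li pre-mixed with anhydrous CeCl3 (THF, −78 °C), a weakly basic nucleophile, should give the β-hydroxysilane 2-[(1R,3Z,7E,11Z)-4-{[(4-methoxybenzyl)oxy]methyl}-8,12-dimethylcyclotetradeca-3,7,11-trien-1-yl]-6-methyl-1-(trimethylsilyl)hept-5-en-2-ol F9, and Peterson elimination with KH in THF gives 27.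

**Further compounds**

F1 | step 13 | (2R,3S)-3-[(tert-butyldimethylsilyl)oxy]-2-[(3Z,7E,11Z)-12-iodo-11-{[(4-methoxybenzyl)oxy]methyl}-3,7-dimethyldodeca-3,7,11-trien-1-yl]-7-methyloct-6-en-1-ol | CC(C)=CCC[C@H](O[Si](C)(C)C(C)(C)C)[C@@H](CO)CC/C(C)=C\CC/C(C)=C/CC/C(COCc1ccc(OC)cc1)=C/I
F2 | step 13 | tert-butyl{[(1Z,5E,9Z,13S,14S)-1-iodo-13-(iodomethyl)-2-{[(4-methoxybenzyl)oxy]methyl}-6,10,18-trimethylnonadeca-1,5,9,17-tetraen-14-yl]oxy}dimethylsilane | CC(C)=CCC[C@H](O[Si](C)(C)C(C)(C)C)[C@@H](CI)CC/C(C)=C\CC/C(C)=C/CC/C(COCc1ccc(OC)cc1)=C/I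
F3 | step 13 | iodo{(2S,3S)-3-[(tert-butyldimethylsilyl)oxy]-2-[(3Z,7E,11Z)-12-iodo-11-{[(4-methoxybenzyl)oxy]methyl}-3,7-dimethyldodeca-3,7,11-trien-1-yl]-7-methyloct-6-en-1-yl}zinc | CC(C)=CCC[C@H](O[Si](C)(C)C(C)(C)C)[C@@H](C[Zn]I)CC/C(C)=C\CC/C(C)=C/CC/C(COCc1ccc(OC)cc1)=C/I
F4 | step 12 | 2-[(4Z,8E,12Z)-13-iodo-12-{[(4-methoxybenzyl)oxy]methyl}-4,8-dimethyltrideca-4,8,12-trien-1-yl]-1,3-dioxolane | C1COC(CCC/C(C)=C\CC/C(C)=C/CC/C(COCc2ccc(OC)cc2)=C/I)O1
F5 | step 12 | (5Z,9E,13Z)-14-iodo-13-{[(4-methoxybenzyl)oxy]methyl}-5,9-dimethyltetradeca-5,9,13-trienal | O=CCCC/C(C)=C\CC/C(C)=C/CC/C(COCc1ccc(OC)cc1)=C/I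
F6 | step 12 | (5Z,9E,13Z)-14-iodo-13-{[(4-methoxybenzyl)oxy]methyl}-5,9-dimethyl-2-methylidenetetradeca-5,9,13-trienal | O=CC(=C)CC/C(C)=C\CC/C(C)=C/CC/C(COCc1ccc(OC)cc1)=C/I
F7 | step 12 | rac-(1Z,5E,9Z)-1-iodo-2-{[(4-methoxybenzyl)oxy]methyl}-6,10,18-trimethyl-13-methylidenenonadeca-1,5,9,17-tetraen-14-ol | CC(C)=CCCC(O)C(=C)CC/C(C)=C\CC/C(C)=C/CC/C(COCc1ccc(OC)cc1)=C/I
F8 | step 12 | (1Z,5E,9Z,14S)-1-iodo-2-{[(4-methoxybenzyl)oxy]methyl}-6,10,18-trimethyl-13-methylidenenonadeca-1,5,9,17-tetraen-14-ol | CC(C)=CCC[C@H](O)C(=C)CC/C(C)=C\CC/C(C)=C/CC/C(COCc1ccc(OC)cc1)=C/I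
F9 | step 16 | 2-[(1R,3Z,7E,11Z)-4-{[(4-methoxybenzyl)oxy]methyl}-8,12-dimethylcyclotetradeca-3,7,11-trien-1-yl]-6-methyl-1-(trimethylsilyl)hept-5-en-2-ol (carbinol epimers) | CC(C)=CCCC(O)(C[Si](C)(C)C)[C@H]1C/C=C(\COCc2ccc(OC)cc2)CC/C=C(\C)CC/C=C(/C)CC1
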